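**Plan**

1. Retrosynthesis first removes three O-benzyl groups, two O-silyl groups and the C4 carbonyl oxygen (C4=O back to C4H2), which leaves a protected (2S)-flavan.
2. Ring C of that flavan is a dihydropyran annulated to the phloroglucinol-type ring A across O1 and C4a, with one stereocentre, the oxygen-bound benzylic C2. It is therefore cut at O1–C2 and C3–C4 into an ortho-quinone methide of ring A and a ring B styrene.
3. The styrene is cut at C7''–C8'' (aldol) into O-benzylvanillin and an aryloxyacetyl imide, which comes from syringaldehyde by O-alkylation (O–C8'') and Wittig methylenation.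
4. Forward: the side chain is joined to ring B first, ring C is then closed onto ring A in one [4+2], C4 is oxidised in two stages, and the protecting groups are removed last.
5. Stereochemistry: C7''(R)/C8''(S) (erythro) come from an oxazolidinone-controlled MgCl2-catalysed anti aldol; C2(S) comes from a chiral N-triflylphosphoramide in the cycloaddition.

Key step: step 10

Assumption: which enantiomer of the phosphoramide delivers 2S cannot be predicted with certainty; it would be chosen by trial.

Locants: flavanone numbering for rings C and A (O1, C2, C3, C4, C4a–C8a), primed locants for ring B, and C7''/C8''/C9'' for the three side-chain carbons (C7'' benzylic, C8'' aryloxy-bearing, C9'' CH2O).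

**Route**

Step 1
Reactants: 1 syringaldehyde
Product: 2 ethyl 2-(4-formyl-2,6-dimethoxyphenoxy)acetate
Conditions: ethyl bromoacetate, K2CO3, DMF, rt
Reagents that add atoms: ethyl bromoacetate, CCOC(=O)CBr
Why: Williamson O-alkylation of a phenol made acidic by its para formyl group with an α-halo ester under mild carbonate base, with no stereocentre involved.

Step 2
Reactants: 2 ethyl 2-(4-formyl-2,6-dimethoxyphenoxy)acetate
Product: 3 ethyl 2-(4-ethenyl-2,6-dimethoxyphenoxy)acetate
Conditions: Ph3PCH3Br, KOtBu, THF, 0 °C (ylide preformed); then 2, −78 → 0 °C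
Reagents that add atoms: methyltriphenylphosphonium bromide, C[P+](c1ccccc1)(c1ccccc1)c1ccccc1.[Br-]
Why: Wittig methylenation with the non-stabilised ylide, which should react with the aryl aldehyde far faster than with the ester, installs the vinyl group that later serves as the 2π partner.

Step 3
Reactants: 3 ethyl 2-(4-ethenyl-2,6-dimethoxyphenoxy)acetate
Product: 4 2-(4-ethenyl-2,6-dimethoxyphenoxy)acetic acid
Conditions: LiOH·H2O, THF/H2O, rt; then 1 M HCl to pH 3, 0 °C
Reagents that add atoms: lithium hydroxide (its oxygen ends in the carboxyl group), [Li+].[OH-]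
Why: Saponification of the ethyl ester by acyl–oxygen cleavage followed by cold, brief acidification should give the acid without touching the styrene.

Step 4
Reactants: 4 2-(4-ethenyl-2,6-dimethoxyphenoxy)acetic acid
Product: 6 (4S)-4-benzyl-3-[2-(4-ethenyl-2,6-dimethoxyphenoxy)acetyl]-1,3-oxazolidin-2-one, via mixed pivalic anhydride 5 (not isolated)
Conditions: PivCl, Et3N, THF, −20 °C; then (S)-4-benzyl-1,3-oxazolidin-2-one, LiCl, −20 °C → rt
Reagents that add atoms: (S)-4-benzyl-1,3-oxazolidin-2-one, O=C1OC[C@H](Cc2ccccc2)N1; pivaloyl chloride (acyl group of intermediate 5 only), CC(C)(C)C(=O)Cl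
Why: N-acylation of the Evans oxazolidinone through the mixed pivalic anhydride with LiCl and Et3N, in which the nitrogen attacks the less hindered aryloxyacetyl carbonyl, avoids acid chlorides and the HCl that could add to the styrene.

Step 5
Reactants: 6 (4S)-4-benzyl-3-[2-(4-ethenyl-2,6-dimethoxyphenoxy)acetyl]-1,3-oxazolidin-2-one; 7 4-(benzyloxy)-3-methoxybenzaldehyde (O-benzylvanillin)
Product: 9 anti-aldol adduct (4S)-4-benzyl-3-[(2R,3R)-3-[4-(benzyloxy)-3-methoxyphenyl]-2-(4-ethenyl-2,6-dimethoxyphenoxy)-3-hydroxypropanoyl]-1,3-oxazolidin-2-one, via trimethylsilyl ether 8 (not isolated)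
Conditions: MgCl2 (0.2 equiv), Et3N, TMSCl, EtOAc, rt; then 1 M HCl/THF (1:5), rt
Reagents that add atoms: chlorotrimethylsilane (silyl group of intermediate 8 only), C[Si](C)(C)Cl
Why: Evans MgCl2-catalysed direct anti aldol of an N-acyloxazolidinone with a non-enolisable aromatic aldehyde: soft enolisation gives the magnesium-chelated Z-enolate, the aldehyde adds on the face opposite the benzyl group of the (S)-auxiliary through a boat-like transition state and TMSCl traps the aldolate, which should set C7''(R) and C8'' in the anti (erythro) relationship (C8'' is labelled R in 9 only because the imide carbonyl outranks C7'').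

Step 6
Reactants: 9 anti-aldol adduct
Product: 10 (1R,2S)-1-[4-(benzyloxy)-3-methoxyphenyl]-2-(4-ethenyl-2,6-dimethoxyphenoxy)propane-1,3-diol
Conditions: LiBH4, MeOH (1 equiv), THF, 0 °C
Reagents that add atoms: none
Why: Reductive removal of the auxiliary with LiBH4, which attacks the exocyclic imide carbonyl, should give the primary alcohol without touching either stereocentre (C8'' is now labelled S) and return the oxazolidinone.

Step 7
Reactants: 10 (1R,2S)-diol
Product: 11 (1R,2S)-1-[4-(benzyloxy)-3-methoxyphenyl]-1,3-bis(tert-butyldimethylsilyloxy)-2-(4-ethenyl-2,6-dimethoxyphenoxy)propane (the ring B styrene)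
Conditions: TBSOTf (2.5 equiv), 2,6-lutidine, CH2Cl2, −78 → 0 °C
Reagents that add atoms: tert-butyldimethylsilyl trifluoromethanesulfonate, CC(C)(C)[Si](C)(C)OS(=O)(=O)C(F)(F)F
Why: A silyl triflate with a hindered pyridine base silylates the primary and the hindered secondary benzylic hydroxyl alike under non-acidic conditions and gives ethers that can later be removed by fluoride without base.

Step 8
Reactants: 12 2,4,6-trihydroxybenzaldehyde
Product: 13 2,4-bis(benzyloxy)-6-hydroxybenzaldehyde
Conditions: BnBr (2.0 equiv), K2CO3 (2.2 equiv), DMF, 0 °C → rt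
Reagents that add atoms: benzyl bromide, BrCc1ccccc1
Why: Williamson benzylation should stop at the dibenzyl ether because the 4-OH and one ortho OH are alkylated while the remaining ortho OH is tied up in a hydrogen bond to the formyl oxygen.

Step 9
Reactants: 13 2,4-bis(benzyloxy)-6-hydroxybenzaldehyde
Product: 14 3,5-bis(benzyloxy)-2-(hydroxymethyl)phenol
Conditions: NaBH4, THF/MeOH, 0 °C; neutral work-up (aq NH4Cl), used at once
Reagents that add atoms: none
Why: NaBH4 reduction of the salicylaldehyde to the salicyl alcohol at 0 °C with a neutral work-up is standard, and the product is used without storage because this electron-rich benzylic alcohol ionises easily.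

Step 10
Reactants: 11 ring B styrene; 14 3,5-bis(benzyloxy)-2-(hydroxymethyl)phenol
Product: 16 protected (2S)-flavan (2S)-5,7-bis(benzyloxy)-2-[4-({(1R,2S)-1-[4-(benzyloxy)-3-methoxyphenyl]-1,3-bis(tert-butyldimethylsilyloxy)propan-2-yl}oxy)-3,5-dimethoxyphenyl]-3,4-dihydro-2H-chromene, via ortho-quinone methide 15 (not isolated)
Conditions: 3,3′-bis(2,4,6-triisopropylphenyl)-BINOL N-triflylphosphoramide (10 mol%, as the single enantiomer that delivers 2S), 5 Å MS, toluene, −40 °C; 14 (2 equiv) added over 6 h by syringe pump; Et3N quench at −40 °C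
Reagents that add atoms: none
Why: Proposed new method: the N-triflylphosphoramide protonates and ionises the benzylic alcohol of 14, and the phenolic oxygen together with the ortho and para benzyloxy groups stabilises the resulting ortho-quinone methide 15, which stays hydrogen-bonded or ion-paired to the chiral anion while the terminal CH2 of styrene 11 attacks the unsubstituted methide carbon and the ring A oxygen closes on the developing benzylic cation in a concerted but asynchronous inverse-demand [4+2]. The closest known reaction type is the chiral Brønsted acid catalysed [4+2] of aryl-substituted ortho-quinone methides, generated from ortho-hydroxybenzhydryl alcohols, with styrenes and other electron-rich alkenes; new here is a methide carbon that carries no substituent. Ring C closes as the six-membered cycloadduct of the O=C–C=CH2 heterodiene and the vinyl group, C3–C4 forming ahead of O1–C2 (in the stepwise limit a phenoxide–cation collapse). The single new stereocentre C2 is set by the catalyst, whose 3,3′-aryl groups shield one face of the bound methide so that the styrene presents one enantioface, while the remote side-chain centres exert no influence. The step needs regioselectivity (aryl at C2), which the polarisation of both partners secures because positive charge develops at the carbon that ring B stabilises. It also needs chemoselectivity over self-condensation of 14 and over ionisation of the benzylic silyl ether or of O1–C2 in the product, which slow addition of 14, low temperature, sieves and a cold basic quench are meant to secure.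

Step 11
Reactants: 16 protected (2S)-flavan
Product: 17 (2S,4RS)-flavan-4-ol (16 with OH at C4, mixture of C4 epimers)
Conditions: DDQ (1.2 equiv), CH2Cl2/pH 7 phosphate buffer (10:1), 0 °C
Reagents that add atoms: water, O
Why: DDQ abstracts hydride from C4, the benzylic position activated by three oxygen donors of ring A (O1 and 5-O ortho, 7-O para to C4a), and water traps the cation, an oxidative benzylic hydroxylation known for 5,7-dialkoxyflavans that leaves C2 untouched and gives a C4 epimer mixture that the next step converges.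

Step 12
Reactants: 17 (2S,4RS)-flavan-4-ol
Product: 18 protected (2S)-flavanone (2S)-5,7-bis(benzyloxy)-2-[4-({(1R,2S)-1-[4-(benzyloxy)-3-methoxyphenyl]-1,3-bis(tert-butyldimethylsilyloxy)propan-2-yl}oxy)-3,5-dimethoxyphenyl]-2,3-dihydro-4H-chromen-4-one
Conditions: Dess–Martin periodinane, pyridine, CH2Cl2, 0 °C → rt
Reagents that add atoms: none
Why: Dess–Martin oxidation of the secondary benzylic alcohol to the aryl ketone under pyridine-buffered conditions removes the C4 stereocentre and should not epimerise C2, which could only be lost through base-induced ring opening to the chalcone.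

Step 13
Reactants: 18 protected (2S)-flavanone
Product: 19 (2S)-5,7-bis(benzyloxy)-2-[4-({(1R,2S)-1-[4-(benzyloxy)-3-methoxyphenyl]-1,3-dihydroxypropan-2-yl}oxy)-3,5-dimethoxyphenyl]-2,3-dihydro-4H-chromen-4-one
Conditions: HF·pyridine, pyridine, THF, 0 °C → rt
Reagents that add atoms: none
Why: Fluoride-mediated cleavage of both silyl ethers with buffered HF·pyridine is chosen over basic fluoride sources, which would open the flavanone to the chalcone and erase C2.

Step 14
Reactants: 19 tri-O-benzyl flavanone diol
Product: 20 target (2S)-5,7-dihydroxy-2-[4-({(1R,2S)-1,3-dihydroxy-1-(4-hydroxy-3-methoxyphenyl)propan-2-yl}oxy)-3,5-dimethoxyphenyl]-2,3-dihydro-4H-chromen-4-one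
Conditions: H2 (1 atm), 10% Pd/C, EtOAc/MeOH, rt, stopped at full conversion
Reagents that add atoms: none
Why: Hydrogenolysis of the three aryl benzyl ethers over Pd/C in neutral solvent should be much faster than cleavage of the secondary benzylic C7''–OH or the cyclic benzylic C2–O1 bond, and the carbonyl, deactivated by the oxygens of ring A, is not expected to be reduced.

**Compound list**

1 | syringaldehyde (4-hydroxy-3,5-dimethoxybenzaldehyde) | COc1cc(C=O)cc(OC)c1O | starting material
2 | ethyl 2-(4-formyl-2,6-dimethoxyphenoxy)acetate | CCOC(=O)COc1c(OC)cc(C=O)cc1OC | intermediate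
3 | ethyl 2-(4-ethenyl-2,6-dimethoxyphenoxy)acetate | CCOC(=O)COc1c(OC)cc(C=C)cc1OC | intermediate
4 | 2-(4-ethenyl-2,6-dimethoxyphenoxy)acetic acid | OC(=O)COc1c(OC)cc(C=C)cc1OC | intermediate
5 | mixed anhydride of 4 with pivalic acid (not isolated) | CC(C)(C)C(=O)OC(=O)COc1c(OC)cc(C=C)cc1OC | intermediate
6 | (4S)-4-benzyl-3-[2-(4-ethenyl-2,6-dimethoxyphenoxy)acetyl]-1,3-oxazolidin-2-one | O=C1OC[C@H](Cc2ccccc2)N1C(=O)COc1c(OC)cc(C=C)cc1OC | intermediate
7 | 4-(benzyloxy)-3-methoxybenzaldehyde (O-benzylvanillin) | COc1cc(C=O)ccc1OCc1ccccc1 | starting material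
8 | O-trimethylsilyl ether of aldol adduct 9 (not isolated) | COc1cc([C@@H](O[Si](C)(C)C)[C@H](C(=O)N2[C@@H](Cc3ccccc3)COC2=O)Oc2c(OC)cc(C=C)cc2OC)ccc1OCc1ccccc1 | intermediate
9 | (4S)-4-benzyl-3-[(2R,3R)-3-[4-(benzyloxy)-3-methoxyphenyl]-2-(4-ethenyl-2,6-dimethoxyphenoxy)-3-hydroxypropanoyl]-1,3-oxazolidin-2-one | COc1cc([C@@H](O)[C@H](C(=O)N2[C@@H](Cc3ccccc3)COC2=O)Oc2c(OC)cc(C=C)cc2OC)ccc1OCc1ccccc1 | intermediate
10 | (1R,2S)-1-[4-(benzyloxy)-3-methoxyphenyl]-2-(4-ethenyl-2,6-dimethoxyphenoxy)propane-1,3-diol | COc1cc([C@@H](O)[C@H](CO)Oc2c(OC)cc(C=C)cc2OC)ccc1OCc1ccccc1 | intermediate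
11 | (1R,2S)-1-[4-(benzyloxy)-3-methoxyphenyl]-1,3-bis(tert-butyldimethylsilyloxy)-2-(4-ethenyl-2,6-dimethoxyphenoxy)propane | COc1cc([C@@H](O[Si](C)(C)C(C)(C)C)[C@H](CO[Si](C)(C)C(C)(C)C)Oc2c(OC)cc(C=C)cc2OC)ccc1OCc1ccccc1 | intermediate
12 | 2,4,6-trihydroxybenzaldehyde | O=Cc1c(O)cc(O)cc1O | starting material
13 | 2,4-bis(benzyloxy)-6-hydroxybenzaldehyde | O=Cc1c(O)cc(OCc2ccccc2)cc1OCc1ccccc1 | intermediate
14 | 3,5-bis(benzyloxy)-2-(hydroxymethyl)phenol | OCc1c(O)cc(OCc2ccccc2)cc1OCc1ccccc1 | intermediate
15 | 3,5-bis(benzyloxy)-6-methylidenecyclohexa-2,4-dien-1-one, the ortho-quinone methide (not isolated) | C=C1C(=O)C=C(OCc2ccccc2)C=C1OCc1ccccc1 | intermediate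
16 | (2S)-5,7-bis(benzyloxy)-2-[4-({(1R,2S)-1-[4-(benzyloxy)-3-methoxyphenyl]-1,3-bis(tert-butyldimethylsilyloxy)propan-2-yl}oxy)-3,5-dimethoxyphenyl]-3,4-dihydro-2H-chromene | COc1cc([C@@H](O[Si](C)(C)C(C)(C)C)[C@H](CO[Si](C)(C)C(C)(C)C)Oc2c(OC)cc([C@@H]3CCc4c(OCc5ccccc5)cc(OCc5ccccc5)cc4O3)cc2OC)ccc1OCc1ccccc1 | intermediate
17 | (2S,4RS)-4-hydroxy derivative of 16 (flavan-4-ol, C4 epimer mixture) | COc1cc([C@@H](O[Si](C)(C)C(C)(C)C)[C@H](CO[Si](C)(C)C(C)(C)C)Oc2c(OC)cc([C@@H]3CC(O)c4c(OCc5ccccc5)cc(OCc5ccccc5)cc4O3)cc2OC)ccc1OCc1ccccc1 | intermediate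
18 | (2S)-5,7-bis(benzyloxy)-2-[4-({(1R,2S)-1-[4-(benzyloxy)-3-methoxyphenyl]-1,3-bis(tert-butyldimethylsilyloxy)propan-2-yl}oxy)-3,5-dimethoxyphenyl]-2,3-dihydro-4H-chromen-4-one | COc1cc([C@@H](O[Si](C)(C)C(C)(C)C)[C@H](CO[Si](C)(C)C(C)(C)C)Oc2c(OC)cc([C@@H]3CC(=O)c4c(OCc5ccccc5)cc(OCc5ccccc5)cc4O3)cc2OC)ccc1OCc1ccccc1 | intermediate
19 | (2S)-5,7-bis(benzyloxy)-2-[4-({(1R,2S)-1-[4-(benzyloxy)-3-methoxyphenyl]-1,3-dihydroxypropan-2-yl}oxy)-3,5-dimethoxyphenyl]-2,3-dihydro-4H-chromen-4-one | COc1cc([C@@H](O)[C@H](CO)Oc2c(OC)cc([C@@H]3CC(=O)c4c(OCc5ccccc5)cc(OCc5ccccc5)cc4O3)cc2OC)ccc1OCc1ccccc1 | intermediate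
20 | (2S)-5,7-dihydroxy-2-[4-({(1R,2S)-1,3-dihydroxy-1-(4-hydroxy-3-methoxyphenyl)propan-2-yl}oxy)-3,5-dimethoxyphenyl]-2,3-dihydro-4H-chromen-4-one | COc1cc([C@@H](O)[C@H](CO)Oc2c(OC)cc([C@@H]3CC(=O)c4c(O)cc(O)cc4O3)cc2OC)ccc1O | target

**Step count**

Total: 14 steps. Longest linear sequence: 12 steps (steps 1–7, then 10–14, from syringaldehyde); steps 8 and 9 form the short branch to ring A.

**Steps most likely to fail, with fallbacks**

Step 10 (the proposed new method). Three processes threaten it. The salicyl alcohol or its methide may condense with itself at the nucleophilic ring A positions faster than it is intercepted by the styrene. The unsubstituted methide may give the catalyst too little to discriminate the styrene enantiofaces. The acid may ionise the benzylic silyl ether, or reopen O1–C2 of the product and so epimerise C2.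

The fallback builds the same flavan by known steps and sets C2 by reagent-controlled reduction followed by an invertive ring closure. It sets out from styrene 11 and aldehyde 13 and returns at flavan 16. Tsuji–Wacker oxidation of 11 (PdCl2, CuCl, O2, DMF/H2O) would give the ring B methyl ketone F1. Claisen–Schmidt condensation of F1 with 13 (KOH, EtOH) would give the 2-hydroxychalcone F2. Hydrogenation of the enone double bond with RhCl(PPh3)3 and H2, which spares benzyl ethers, would give the dihydrochalcone F3. Corey–Bakshi–Shibata reduction of F3 with the (S)-methyl oxazaborolidine and BH3·SMe2 would give the (R)-carbinol F4. Mitsunobu cyclisation of F4 (PPh3, DIAD, THF) would then join the ring A phenol oxygen to C2 with inversion and deliver 16.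

Step 5. The aryloxy oxygen and its flanking methoxy groups may compete for magnesium and loosen the chelated transition state, which would erode or reverse the anti selectivity. Retro-aldol of the adduct from an electron-rich aldehyde may also hold conversion down before silylation.

The fallback relies on the firmly established boron syn aldol and then inverts C7''. It sets out from acid 4 and returns at styrene 11. Acylation of (R)-4-benzyl-1,3-oxazolidin-2-one through anhydride 5 would give the enantiomeric imide F5. Bu2BOTf and iPr2NEt in CH2Cl2 followed by aldehyde 7 would give the Evans syn adduct F6. LiBH4 would give the threo diol F7. TBSCl and imidazole would silylate only the primary hydroxyl to give the silyl ether F8. Mitsunobu esterification with 4-nitrobenzoic acid (PPh3, DIAD) would invert C7'' and give the erythro 4-nitrobenzoate F9. K2CO3 in MeOH would release the erythro secondary alcohol F10. TBSOTf and 2,6-lutidine would convert F10 into 11.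

Step 11. The C4 cation may lose a C3 proton instead of capturing water, which leads to the flav-3-ene and on to the flavylium ion. The quinone may also abstract hydride at C7'' (a dialkoxybenzylic silyl ether) or at C2.

The fallback replaces hydride abstraction by a quinone with acetoxylation by a metal acetate, which delivers the oxygen as a stable ester that cannot be dehydrogenated further. It sets out from flavan 16 and returns at flavan-4-ol 17. Pb(OAc)4 in benzene would give the 4-acetoxyflavan F11. LiOH in THF/H2O would convert F11 into 17, whether by acyl cleavage or by ionisation and capture of water.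

**Further compounds**

F1 | step 10 | ring B methyl ketone: 11 with the vinyl group replaced by acetyl | COc1cc([C@@H](O[Si](C)(C)C(C)(C)C)[C@H](CO[Si](C)(C)C(C)(C)C)Oc2c(OC)cc(C(C)=O)cc2OC)ccc1OCc1ccccc1
F2 | step 10 | (E)-2-hydroxychalcone: ring B aryl ketone joined through CH=CH to the 2,4-bis(benzyloxy)-6-hydroxyphenyl group | COc1cc([C@@H](O[Si](C)(C)C(C)(C)C)[C@H](CO[Si](C)(C)C(C)(C)C)Oc2c(OC)cc(C(=O)/C=C/c3c(O)cc(OCc4ccccc4)cc3OCc3ccccc3)cc2OC)ccc1OCc1ccccc1
F3 | step 10 | dihydrochalcone: F2 with the enone C=C saturated | COc1cc([C@@H](O[Si](C)(C)C(C)(C)C)[C@H](CO[Si](C)(C)C(C)(C)C)Oc2c(OC)cc(C(=O)CCc3c(O)cc(OCc4ccccc4)cc3OCc3ccccc3)cc2OC)ccc1OCc1ccccc1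
F4 | step 10 | (R)-carbinol: F3 with the ketone reduced to the (1R)-alcohol | COc1cc([C@@H](O[Si](C)(C)C(C)(C)C)[C@H](CO[Si](C)(C)C(C)(C)C)Oc2c(OC)cc([C@H](O)CCc3c(O)cc(OCc4ccccc4)cc3OCc3ccccc3)cc2OC)ccc1OCc1ccccc1
F5 | step 5 | (4R)-4-benzyl-3-[2-(4-ethenyl-2,6-dimethoxyphenoxy)acetyl]-1,3-oxazolidin-2-one | O=C1OC[C@@H](Cc2ccccc2)N1C(=O)COc1c(OC)cc(C=C)cc1OC
F6 | step 5 | syn adduct (4R)-4-benzyl-3-[(2R,3S)-3-[4-(benzyloxy)-3-methoxyphenyl]-2-(4-ethenyl-2,6-dimethoxyphenoxy)-3-hydroxypropanoyl]-1,3-oxazolidin-2-one | COc1cc([C@H](O)[C@H](C(=O)N2[C@H](Cc3ccccc3)COC2=O)Oc2c(OC)cc(C=C)cc2OC)ccc1OCc1ccccc1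
F7 | step 5 | threo diol (1S,2S)-1-[4-(benzyloxy)-3-methoxyphenyl]-2-(4-ethenyl-2,6-dimethoxyphenoxy)propane-1,3-diol | COc1cc([C@H](O)[C@H](CO)Oc2c(OC)cc(C=C)cc2OC)ccc1OCc1ccccc1
F8 | step 5 | (1S,2S)-1-[4-(benzyloxy)-3-methoxyphenyl]-3-(tert-butyldimethylsilyloxy)-2-(4-ethenyl-2,6-dimethoxyphenoxy)propan-1-ol | COc1cc([C@H](O)[C@H](CO[Si](C)(C)C(C)(C)C)Oc2c(OC)cc(C=C)cc2OC)ccc1OCc1ccccc1
F9 | step 5 | (1R,2S)-1-[4-(benzyloxy)-3-methoxyphenyl]-3-(tert-butyldimethylsilyloxy)-2-(4-ethenyl-2,6-dimethoxyphenoxy)propyl 4-nitrobenzoate | COc1cc([C@@H](OC(=O)c2ccc(cc2)[N+](=O)[O-])[C@H](CO[Si](C)(C)C(C)(C)C)Oc2c(OC)cc(C=C)cc2OC)ccc1OCc1ccccc1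
F10 | step 5 | (1R,2S)-1-[4-(benzyloxy)-3-methoxyphenyl]-3-(tert-butyldimethylsilyloxy)-2-(4-ethenyl-2,6-dimethoxyphenoxy)propan-1-ol | COc1cc([C@@H](O)[C@H](CO[Si](C)(C)C(C)(C)C)Oc2c(OC)cc(C=C)cc2OC)ccc1OCc1ccccc1
F11 | step 11 | (2S,4RS)-4-acetoxy derivative of 16 (4-acetoxyflavan, C4 epimer mixture) | COc1cc([C@@H](O[Si](C)(C)C(C)(C)C)[C@H](CO[Si](C)(C)C(C)(C)C)Oc2c(OC)cc([C@@H]3CC(OC(C)=O)c4c(OCc5ccccc5)cc(OCc5ccccc5)cc4O3)cc2OC)ccc1OCc1ccccc1
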